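**Assumption:** atoms are numbered as in the daucane skeleton (C1 quaternary ring-fusion carbon with methyl, C4 carbinol carbon with isopropyl, C5 ring-fusion CH, C6 ester carbon, C8=C9 ring alkene); the target is the (3R,3aS,4S,8aR) isomer in azulene numbering (jaeschkeanadiol 6-veratrate).

## Retrosynthetic overview

1. Ester last: acylate the C6–OH of jaeschkeanadiol 18; C6–OH comes from C6 ketone 17 by hydride delivery directed by the C4–OH.
2. The seven-membered ring is formed second, on a purchased cyclopentane, by ring-closing metathesis (C8=C9) of a C1-allyl and a C7-methallyl arm that sit trans on the cyclopentane.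
3. Key bond C6–C7: C6 as an acyl anion (alkoxide-assisted lithio-1,3-dithiane) plus methallyl bromide, two carbons that are both electrophilic in their normal forms.
4. C4 carbinol from i-PrMgCl on the C4 ketone anti to C5; C5–C6 from the silyl enol ether plus 1,3-dithienium, so C6 arrives already masked.
5. C1 quaternary centre from Cu-catalysed asymmetric conjugate addition of Me3Al to 3-allylcyclopent-2-enone (made from 3-ethoxycyclopent-2-enone and allylMgBr).

## Route

Step 1
Reactants: 1 3-ethoxycyclopent-2-en-1-one; 2 allylmagnesium bromide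
Product: 4 3-allylcyclopent-2-en-1-one, via bromomagnesium 1-allyl-3-ethoxycyclopent-2-en-1-olate 3 (not isolated)
Conditions: 2 (1.2 equiv), THF, 0 °C; then 1 M aq HCl, 0 °C, 15 min
Reagents that add atoms: water, O
Why: Stork–Danheiser sequence, in which the Grignard adds 1,2 to the vinylogous ester carbonyl and brief cold acid ionises the tertiary allylic alcohol, water adds at the ethoxy carbon and ethanol is lost, giving the transposed enone with no stereocentre (short cold acid contact keeps the skipped diene out of conjugation).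

Step 2
Reactants: 4 3-allylcyclopent-2-en-1-one; 5 trimethylaluminium
Product: 7 (R)-triethyl[(3-allyl-3-methylcyclopent-1-en-1-yl)oxy]silane, via dimethylaluminium enolate of (R)-3-allyl-3-methylcyclopentanone 6 (not isolated)
Conditions: 5 (1.5 equiv), Cu(O2CC4H3S) (copper thiophene-2-carboxylate, 5 mol %), chiral biphenol-derived phosphoramidite with a bis(1-arylethyl)amino group (10 mol %, enantiomer chosen to give R at C1), Et2O, −30 °C; then Et3SiOTf, −30 → 0 °C
Reagents that add atoms: triethylsilyl trifluoromethanesulfonate, CC[Si](CC)(CC)OS(=O)(=O)C(F)(F)F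
Why: Copper-catalysed asymmetric conjugate addition of a trialkylaluminium to a β,β-disubstituted cyclopentenone (Alexakis/Hoveyda type) creates the C1 quaternary stereocentre with the face set by the ligand (R), and O-silylation of the aluminium enolate keeps the enolate at C5.

Step 3
Reactants: 7 (R)-triethyl[(3-allyl-3-methylcyclopent-1-en-1-yl)oxy]silane; 8 1,3-dithiane
Product: 10 (2R,3R)-3-allyl-2-(1,3-dithian-2-yl)-3-methylcyclopentan-1-one, via 1,3-dithian-2-ylium tetrafluoroborate 9 (not isolated)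
Conditions: 8, Ph3CBF4, CH2Cl2, reflux, 30 min; then 7, CH2Cl2/MeNO2, −78 °C; aq NaHCO3
Reagents that add atoms: none
Why: Paterson–Price alkylation of a silyl enol ether by the 1,3-dithienium cation (Mukaiyama-type) forms C5–C6 regiospecifically and installs C6 as a dithiane; the cation enters anti to the longer allyl arm so C6 ends cis to the C1 methyl, with only modest expected dr (about 3:1) that is upgraded by chromatography and by DBU re-equilibration of the unwanted C5 epimer (C5–H is α to the ketone).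

Step 4
Reactants: 10 (2R,3R)-3-allyl-2-(1,3-dithian-2-yl)-3-methylcyclopentan-1-one; 11 isopropylmagnesium chloride
Product: 12 (1R,2R,3R)-3-allyl-2-(1,3-dithian-2-yl)-3-methyl-1-(propan-2-yl)cyclopentan-1-ol
Conditions: 11 (1.5 equiv), LaCl3·2LiCl (30 mol %), THF, 0 °C; aq NH4Cl
Reagents that add atoms: none
Why: Lanthanum-promoted Grignard 1,2-addition (Knochel conditions) outcompetes enolisation and reduction, and isopropyl attacks the C4 carbonyl face opposite the bulky dithianyl group on C5, which sets C4 with OH cis to C6.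

Step 5
Reactants: 12 (1R,2R,3R)-3-allyl-2-(1,3-dithian-2-yl)-3-methyl-1-(propan-2-yl)cyclopentan-1-ol; 13 3-bromo-2-methylprop-1-ene
Product: 15 (1R,2R,3R)-3-allyl-3-methyl-2-[2-(2-methylprop-2-en-1-yl)-1,3-dithian-2-yl]-1-(propan-2-yl)cyclopentan-1-ol, via dilithiated alkoxide-dithianide 14 (not isolated)
Conditions: t-BuLi (2.3 equiv), HMPA, THF, −78 → −30 °C; then 13, −78 °C → rt; aq NH4Cl
Reagents that add atoms: none
Why: Corey–Seebach acyl-anion alkylation, in which the first equivalent of t-BuLi makes the C4 alkoxide that guides the second to the dithiane C–H, and the resulting C6 carbanion (a masked acyl anion) displaces bromide from the allylic halide by SN2, so carbonyl carbon C6 and allylic carbon C7, both electrophilic in their normal forms, are joined without creating a stereocentre.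

Step 6
Reactants: 15 (1R,2R,3R)-3-allyl-3-methyl-2-[2-(2-methylprop-2-en-1-yl)-1,3-dithian-2-yl]-1-(propan-2-yl)cyclopentan-1-ol
Product: 16 (3R,3aR,8aR)-6,8a-dimethyl-3-(propan-2-yl)-2,3,3a,5,8,8a-hexahydro-1H-spiro[azulene-4,2'-[1,3]dithian]-3-ol
Conditions: second-generation Grubbs catalyst RuCl2(=CHPh)(H2IMes)(PCy3) (5 mol %), CH2Cl2 (5 mM), 40 °C
Reagents that add atoms: none
Why: Ring-closing metathesis between the monosubstituted and the 1,1-disubstituted alkene gives the trisubstituted Z cycloheptene C8=C9 with loss of ethene, and because the two arms are trans on the cyclopentane the 5-7 ring fusion is trans; the ruthenium carbene tolerates the dithiane and the free tertiary alcohol.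

Step 7
Reactants: 16 (3R,3aR,8aR)-6,8a-dimethyl-3-(propan-2-yl)-2,3,3a,5,8,8a-hexahydro-1H-spiro[azulene-4,2'-[1,3]dithian]-3-ol
Product: 17 (3R,3aR,8aR)-3-hydroxy-6,8a-dimethyl-3-(propan-2-yl)-2,3,3a,5,8,8a-hexahydroazulen-4(1H)-one
Conditions: MeI (excess), NaHCO3, MeCN/H2O 4:1, 40 °C
Reagents that add atoms: water, O
Why: S-methylation then hydrolysis of the dithiane (Fetizon-type dethioacetalisation) under bicarbonate buffering unmasks the C6 ketone without touching the alkene or the tertiary alcohol, and C5 keeps its configuration because C6 anti to the C4 isopropyl group is also the thermodynamically preferred arrangement.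

Step 8
Reactants: 17 (3R,3aR,8aR)-3-hydroxy-6,8a-dimethyl-3-(propan-2-yl)-2,3,3a,5,8,8a-hexahydroazulen-4(1H)-one
Product: 18 (3R,3aS,4S,8aR)-6,8a-dimethyl-3-(propan-2-yl)-1,2,3,3a,4,5,8,8a-octahydroazulene-3,4-diol (jaeschkeanadiol)
Conditions: Me4NBH(OAc)3, MeCN/AcOH 1:1, −30 °C; aq NaHCO3
Reagents that add atoms: none
Why: Evans–Saksena hydroxyl-directed reduction, in which the C4 hydroxyl exchanges onto boron and hydride is delivered intramolecularly to the carbonyl face on the side of that oxygen, which sets C6 as S (H-6 anti to H-5, as in jaeschkeanadiol).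

Step 9
Reactants: 18 jaeschkeanadiol; 19 3,4-dimethoxybenzoyl chloride
Product: 20 (3R,3aS,4S,8aR)-3-hydroxy-6,8a-dimethyl-3-(propan-2-yl)-1,2,3,3a,4,5,8,8a-octahydroazulen-4-yl 3,4-dimethoxybenzoate
Conditions: 19 (1.3 equiv), Et3N, DMAP (10 mol %), CH2Cl2, 0 °C → rt
Reagents that add atoms: none
Why: DMAP-catalysed acyl transfer esterifies only the secondary C6 hydroxyl because the tertiary C4 hydroxyl is too hindered, and no stereocentre is touched.

## Compound list

1 | 3-ethoxycyclopent-2-en-1-one | CCOC1=CC(=O)CC1 | starting material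
2 | allylmagnesium bromide | C=CC[Mg]Br | starting material
3 | bromomagnesium 1-allyl-3-ethoxycyclopent-2-en-1-olate (racemic) | CCOC1=CC(CC=C)(O[Mg]Br)CC1 | intermediate
4 | 3-allylcyclopent-2-en-1-one | C=CCC1=CC(=O)CC1 | intermediate
5 | trimethylaluminium | C[Al](C)C | starting material
6 | dimethylaluminium (R)-3-allyl-3-methylcyclopent-1-en-1-olate | C=CC[C@@]1(C)CCC(O[Al](C)C)=C1 | intermediate
7 | (R)-triethyl[(3-allyl-3-methylcyclopent-1-en-1-yl)oxy]silane | C=CC[C@@]1(C)CCC(O[Si](CC)(CC)CC)=C1 | intermediate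
8 | 1,3-dithiane | C1CSCSC1 | starting material
9 | 1,3-dithian-2-ylium tetrafluoroborate | [CH+]1SCCCS1.F[B-](F)(F)F | intermediate
10 | (2R,3R)-3-allyl-2-(1,3-dithian-2-yl)-3-methylcyclopentan-1-one (dithianyl cis to methyl) | C=CC[C@@]1(C)CCC(=O)[C@@H]1C2SCCCS2 | intermediate
11 | isopropylmagnesium chloride | CC(C)[Mg]Cl | starting material
12 | (1R,2R,3R)-3-allyl-2-(1,3-dithian-2-yl)-3-methyl-1-(propan-2-yl)cyclopentan-1-ol (OH cis to dithianyl and methyl) | C=CC[C@@]1(C)CC[C@@](O)(C(C)C)[C@@H]1C2SCCCS2 | intermediate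
13 | 3-bromo-2-methylprop-1-ene (methallyl bromide) | C=C(C)CBr | starting material
14 | dilithium salt of 12 (C4 alkoxide, C6 dithianyl carbanion) | [Li+].[Li+].C=CC[C@@]1(C)CC[C@@]([O-])(C(C)C)[C@@H]1[C-]2SCCCS2 | intermediate
15 | (1R,2R,3R)-3-allyl-3-methyl-2-[2-(2-methylprop-2-en-1-yl)-1,3-dithian-2-yl]-1-(propan-2-yl)cyclopentan-1-ol | C=CC[C@@]1(C)CC[C@@](O)(C(C)C)[C@@H]1C2(CC(C)=C)SCCCS2 | intermediate
16 | (3R,3aR,8aR)-6,8a-dimethyl-3-(propan-2-yl)-2,3,3a,5,8,8a-hexahydro-1H-spiro[azulene-4,2'-[1,3]dithian]-3-ol (trans-fused; C6 dithioketal of 17) | C12(SCCCS1)CC(C)=CC[C@@]3(C)CC[C@@](O)(C(C)C)[C@H]23 | intermediate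
17 | (3R,3aR,8aR)-3-hydroxy-6,8a-dimethyl-3-(propan-2-yl)-2,3,3a,5,8,8a-hexahydroazulen-4(1H)-one | O=C2CC(C)=CC[C@@]3(C)CC[C@@](O)(C(C)C)[C@H]23 | intermediate
18 | (3R,3aS,4S,8aR)-6,8a-dimethyl-3-(propan-2-yl)-1,2,3,3a,4,5,8,8a-octahydroazulene-3,4-diol (jaeschkeanadiol) | O[C@H]2CC(C)=CC[C@@]3(C)CC[C@@](O)(C(C)C)[C@H]23 | intermediate
19 | 3,4-dimethoxybenzoyl chloride | COc1ccc(C(=O)Cl)cc1OC | starting material
20 | (3R,3aS,4S,8aR)-3-hydroxy-6,8a-dimethyl-3-(propan-2-yl)-1,2,3,3a,4,5,8,8a-octahydroazulen-4-yl 3,4-dimethoxybenzoate | COc1ccc(C(=O)O[C@H]2CC(C)=CC[C@@]3(C)CC[C@@](O)(C(C)C)[C@H]23)cc1OC | target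

## Step count and risks

Total step count: 9. Longest linear sequence: 9 (fully linear from 1).

The three steps most likely to fail:

**Step 3 (C5 configuration in the dithienium alkylation).** Methyl and allyl on C1 differ little in size, so substrate control at C5 may be poor. The fallback sets C5 by catalyst control and sets out from 7. Kobayashi-type asymmetric hydroxymethylation (aqueous formaldehyde, Sc(OTf)3, chiral 6,6'-bis(1-hydroxy-2,2-dimethylpropyl)-2,2'-bipyridine, DME/H2O) gives (2S,3R)-3-allyl-2-(hydroxymethyl)-3-methylcyclopentan-1-one F1. Isopropylmagnesium chloride with LaCl3·2LiCl (3 equiv of Grignard) then adds anti to the hydroxymethyl arm to give (1R,2S,3R)-3-allyl-2-(hydroxymethyl)-3-methyl-1-(propan-2-yl)cyclopentan-1-ol F2. TEMPO/PhI(OAc)2 oxidises only the primary alcohol to (1R,2R,5R)-5-allyl-2-hydroxy-5-methyl-2-(propan-2-yl)cyclopentane-1-carbaldehyde F3. Thioacetalisation with propane-1,3-dithiol and BF3·OEt2 at −20 °C comes back to the route at 12.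

**Step 5 (metalation and alkylation of the hindered dithiane).** C6–H sits between two quaternary carbons and may resist deprotonation. The fallback moves the acyl-anion alkylation to a stage where C5 is sp2 and sets out from 10. Et3SiOTf/Et3N gives the tetrasubstituted enol ether (R)-triethyl{[3-allyl-2-(1,3-dithian-2-yl)-3-methylcyclopent-1-en-1-yl]oxy}silane F4. n-BuLi (THF, −40 °C) removes the now allylic, doubly sulfur-stabilised C6–H, and methallyl bromide alkylates at C6 to give (R)-triethyl{[3-allyl-3-methyl-2-[2-(2-methylprop-2-en-1-yl)-1,3-dithian-2-yl]cyclopent-1-en-1-yl]oxy}silane F5. Bu4NF/AcOH releases (2R,3R)-3-allyl-3-methyl-2-[2-(2-methylprop-2-en-1-yl)-1,3-dithian-2-yl]cyclopentan-1-one F6, with C5 equilibrated by DBU. Isopropylmagnesium chloride with LaCl3·2LiCl comes back to the route at 15.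

**Step 8 (facial selectivity of the ketone reduction).** The tertiary C4–OH may not load onto boron, and external hydride is expected to give the C6 epimer. The fallback makes that epimer on purpose and inverts it, setting out from 17. NaBH4/CeCl3 (MeOH, −40 °C) attacks from the exposed face to give (3R,3aS,4R,8aR)-6,8a-dimethyl-3-(propan-2-yl)-1,2,3,3a,4,5,8,8a-octahydroazulene-3,4-diol F7. Mitsunobu esterification with 3,4-dimethoxybenzoic acid (PPh3, DIAD, toluene) installs the ester with inversion at C6 and comes back to the route at 20.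

Further compounds

F1 | step 3 | (2S,3R)-3-allyl-2-(hydroxymethyl)-3-methylcyclopentan-1-one | C=CC[C@@]1(C)CCC(=O)[C@@H]1CO
F2 | step 3 | (1R,2S,3R)-3-allyl-2-(hydroxymethyl)-3-methyl-1-(propan-2-yl)cyclopentan-1-ol | C=CC[C@@]1(C)CC[C@@](O)(C(C)C)[C@@H]1CO
F3 | step 3 | (1R,2R,5R)-5-allyl-2-hydroxy-5-methyl-2-(propan-2-yl)cyclopentane-1-carbaldehyde | C=CC[C@@]1(C)CC[C@@](O)(C(C)C)[C@@H]1C=O
F4 | step 5 | (R)-triethyl{[3-allyl-2-(1,3-dithian-2-yl)-3-methylcyclopent-1-en-1-yl]oxy}silane | C=CC[C@@]1(C)CCC(O[Si](CC)(CC)CC)=C1C2SCCCS2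
F5 | step 5 | (R)-triethyl{[3-allyl-3-methyl-2-[2-(2-methylprop-2-en-1-yl)-1,3-dithian-2-yl]cyclopent-1-en-1-yl]oxy}silane | C=CC[C@@]1(C)CCC(O[Si](CC)(CC)CC)=C1C2(CC(C)=C)SCCCS2
F6 | step 5 | (2R,3R)-3-allyl-3-methyl-2-[2-(2-methylprop-2-en-1-yl)-1,3-dithian-2-yl]cyclopentan-1-one | C=CC[C@@]1(C)CCC(=O)[C@@H]1C2(CC(C)=C)SCCCS2
F7 | step 8 | (3R,3aS,4R,8aR)-6,8a-dimethyl-3-(propan-2-yl)-1,2,3,3a,4,5,8,8a-octahydroazulene-3,4-diol | O[C@@H]2CC(C)=CC[C@@]3(C)CC[C@@](O)(C(C)C)[C@H]23
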